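**Plan**
Notation: unit 1 is the 6-linked flavone and unit 2 the 8-linked one. In each, ring A is the benzo ring, ring C the pyranone and ring B the anisyl group, with chromen-4-one numbering.
Cuts, in order: the alkyl groups on O5 and O7 of unit 1 and on O5 of unit 2; ring C of unit 2 at O1–C2, C2–C3 and C4–C4a; ring A of unit 2 at C8–C8a, C8a–C4a and C6–C7; the bond from C6 of unit 1 to the alkyne.
Enabling feature: in ring A of unit 2 the biaryl carbon C8 sits between C8a (bearing O1) and C7 (bearing OMe), with the third oxygen on C5 and hydrogen on C6. A cyclobutenone/ynol ether benzannulation lays down this hydroxyl/substituent/alkoxy sequence in one operation.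
Forward: acacetin 1 supplies all three rings of unit 1 and is armed at C6 (iodide 4, methoxyalkyne 8). Ring A of unit 2 is grown on the alkyne with cyclobutenone 9 (phenol 14), ring B comes with aldehyde 17, ring C closes oxidatively (19), and BCl3 unmasks 20.
Stereochemistry: the target has no stereocentre. The C6–C8 axis carries no descriptor and is formed racemic, and the E-alkene of the chalcone is consumed.

Key step: step 5

Assumption: the hindered biaryl axis is drawn without configuration, so the racemate is the goal. Acacetin and 3-ethoxycyclobut-2-en-1-one are taken as catalogue compounds.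

**Step 1**
Reactants: 1 acacetin (5,7-dihydroxy-2-(4-methoxyphenyl)chromen-4-one)
Product: 2 5-hydroxy-7-isopropoxy-2-(4-methoxyphenyl)chromen-4-one
Conditions: 2-bromopropane (1.2 equiv), K2CO3, DMF, 60 °C
Reagents that add atoms: 2-bromopropane, CC(C)Br
Why: Williamson etherification should touch only O7, because the 7-hydroxyl is the more acidic, unchelated phenol while the 5-hydroxyl is held in a hydrogen bond to the C4 carbonyl.

**Step 2**
Reactants: 2 5-hydroxy-7-isopropoxy-2-(4-methoxyphenyl)chromen-4-one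
Product: 3 5-hydroxy-6-iodo-7-isopropoxy-2-(4-methoxyphenyl)chromen-4-one
Conditions: BnMe3N·ICl2 (1.05 equiv), CaCO3, CH2Cl2/MeOH, rt
Reagents that add atoms: benzyltrimethylammonium dichloroiodate, C[N+](C)(C)Cc1ccccc1.Cl[I-]Cl
Why: Electrophilic aromatic iodination with the dichloroiodate/carbonate system is established to attack 5-hydroxy-7-alkoxyflavones at C6, the carbon ortho to the free phenol, rather than at C8, and one equivalent should prevent a second iodination.

**Step 3**
Reactants: 3 5-hydroxy-6-iodo-7-isopropoxy-2-(4-methoxyphenyl)chromen-4-one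
Product: 4 6-iodo-7-isopropoxy-5-methoxy-2-(4-methoxyphenyl)chromen-4-one
Conditions: MeI (excess), K2CO3, DMF, 50 °C, sealed flask
Reagents that add atoms: iodomethane, CI
Why: Williamson methylation under forcing carbonate conditions overcomes the hydrogen bond of the peri phenol, as is routine for 6-halo-5-hydroxyflavones, and masks the oxygen that would otherwise add to the neighbouring ynol ether.

**Step 4**
Reactants: 4 6-iodo-7-isopropoxy-5-methoxy-2-(4-methoxyphenyl)chromen-4-one; 5 chloroacetaldehyde dimethyl acetal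
Product: 8 7-isopropoxy-5-methoxy-6-(methoxyethynyl)-2-(4-methoxyphenyl)chromen-4-one, via lithium methoxyacetylide 6 (not isolated), via methoxyethynylzinc chloride 7 (not isolated)
Conditions: 5 (3 equiv), Et2NH/n-BuLi (3 equiv per 5), THF, 0 °C; ZnCl2 (excess), 0 °C → rt; then 4, Pd(PPh3)4 (5 mol %), THF, rt → 45 °C; neutral work-up, basic alumina
Reagents that add atoms: none
Why: Negishi coupling should work because twofold elimination of the chloroacetal by amide base gives the acetylide, zinc lowers its basicity enough to spare the pyranone, and alkoxyethynylzinc chlorides are proven partners of aryl iodides under zerovalent palladium catalysis, the slim sp nucleophile fitting between the two ortho alkoxy groups.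

**Step 5**
Reactants: 8 7-isopropoxy-5-methoxy-6-(methoxyethynyl)-2-(4-methoxyphenyl)chromen-4-one; 9 3-ethoxycyclobut-2-en-1-one
Product: 14 6-(4-ethoxy-2-hydroxy-6-methoxyphenyl)-7-isopropoxy-5-methoxy-2-(4-methoxyphenyl)chromen-4-one, via ethoxyvinylketene 10 (not isolated), via vinylcyclobutenone adduct 11 (not isolated), via dienylketene 12 (not isolated), via cyclohexadienone 13 (not isolated)
Conditions: 9 (2.5 equiv, in portions), PhMe (0.5 M), base-washed sealed tube, 110 → 140 °C; then cat. K2CO3, MeOH, rt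
Reagents that add atoms: none
Why: This is a Danheiser benzannulation, the known union of a cyclobutenone with an alkoxyalkyne: heat opens 9 by a conrotatory four-electron process to ethoxyvinylketene 10, and the aryl-bearing alkyne carbon of 8, made nucleophilic by the methoxy group on its neighbour, attacks the ketene carbonyl carbon in a [2+2] cycloaddition giving 11 (new bonds C8–C8a and C6–C7 of unit 2). Cyclobutenone 11 opens reversibly to dienylketene 12, and the isomer with the ketene and ethoxyvinyl groups cis on the central double bond is drained by a disrotatory six-electron electrocyclisation (bond C8a–C4a), the single ring closure of the step, to dienone 13, which tautomerises irreversibly to phenol 14. The only selectivity required is regiochemical and the polarity of the ynol ether fixes it, so that hydroxyl and methoxy end up on either side of the biaryl carbon; since both carbons next to the ethoxy-bearing carbon of 10 carry only hydrogen, even a direct [4+2] addition would converge on the same arene. No stereocentre survives, because the sp3 carbon of 11 is planarised on ring opening and the crowded C6–C8 axis is formed as a racemate. As a methyl ether, 8 lacks the β-hydrogen that lets higher alkoxyalkynes fragment to ketene and alkene on heating, and the neutral medium should leave the aryl ethers and the pyranone of unit 1 untouched. Excess 9 compensates for ketene lost to self-reaction, and the brief methanolysis returns any phenol that was O-acylated by 10.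

**Step 6**
Reactants: 14 6-(4-ethoxy-2-hydroxy-6-methoxyphenyl)-7-isopropoxy-5-methoxy-2-(4-methoxyphenyl)chromen-4-one
Product: 16 6-(3-acetyl-4-ethoxy-2-hydroxy-6-methoxyphenyl)-7-isopropoxy-5-methoxy-2-(4-methoxyphenyl)chromen-4-one, via aryl acetate 15 (not isolated)
Conditions: Ac2O (2 equiv), BF3·OEt2 (4 equiv), ClCH2CH2Cl, 0 → 60 °C; then H2O/MeOH, 50 °C
Reagents that add atoms: acetic anhydride, CC(=O)OC(C)=O
Why: BF3-promoted O-acetylation and Fries-type migration should place the acetyl group on the one free carbon ortho to the phenol (future C4a), as is the rule for 3,5-dialkoxyphenols where chelation between phenol oxygen and the new carbonyl makes the ortho ketone the sink, while BF3 is too mild to cleave the aryl ethers and the boron-complexed flavone ring is deactivated.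

**Step 7**
Reactants: 16 6-(3-acetyl-4-ethoxy-2-hydroxy-6-methoxyphenyl)-7-isopropoxy-5-methoxy-2-(4-methoxyphenyl)chromen-4-one; 17 4-methoxybenzaldehyde
Product: 18 6-{4-ethoxy-2-hydroxy-6-methoxy-3-[(E)-3-(4-methoxyphenyl)prop-2-enoyl]phenyl}-7-isopropoxy-5-methoxy-2-(4-methoxyphenyl)chromen-4-one
Conditions: 17 (1.5 equiv), KOH (50 % aq.), EtOH, rt; then 1 M HCl to pH 5
Reagents that add atoms: none
Why: Claisen–Schmidt condensation of a 2-hydroxy-4,6-dialkoxyacetophenone with a non-enolisable aldehyde is standard and gives the E-enone under thermodynamic control, and any reversible hydroxide opening of the pyranone of unit 1 can only reclose to the same ring because O5 is methylated.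

**Step 8**
Reactants: 18 the (E)-chalcone of step 7
Product: 19 5-ethoxy-8-[7-isopropoxy-5-methoxy-2-(4-methoxyphenyl)-4-oxochromen-6-yl]-7-methoxy-2-(4-methoxyphenyl)chromen-4-one
Conditions: I2 (10 mol %), DMSO, 130 °C
Reagents that add atoms: none
Why: Iodine-catalysed oxidative cyclisation of a 2'-hydroxychalcone (6-endo oxa-Michael closure, α-iodination, loss of HI, DMSO as terminal oxidant) is the standard flavone synthesis, and since only the oxygen on C8a is free, ring C of unit 2 can close in one direction only, which locks the 8-linkage.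

**Step 9**
Reactants: 19 5-ethoxy-8-[7-isopropoxy-5-methoxy-2-(4-methoxyphenyl)-4-oxochromen-6-yl]-7-methoxy-2-(4-methoxyphenyl)chromen-4-one
Product: 20 8-[5,7-dihydroxy-2-(4-methoxyphenyl)-4-oxochromen-6-yl]-5-hydroxy-7-methoxy-2-(4-methoxyphenyl)chromen-4-one (CNP0146326.0)
Conditions: BCl3 (1 M in CH2Cl2, 8 equiv), CH2Cl2, −78 → 0 °C; then H2O
Reagents that add atoms: none
Why: Selective BCl3 ether cleavage should work because chelation to each C4 carbonyl steers boron to the two peri alkoxy groups (5-OMe of unit 1, 5-OEt of unit 2) and the secondary isopropyl ether ionises readily, whereas the unchelated methyl ethers on C7 of unit 2 and on both rings B are inert to BCl3 at or below 0 °C.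

**Compound list**
1 | acacetin, 5,7-dihydroxy-2-(4-methoxyphenyl)chromen-4-one | COc1ccc(cc1)-c1cc(=O)c2c(O)cc(O)cc2o1 | starting material
2 | 5-hydroxy-7-isopropoxy-2-(4-methoxyphenyl)chromen-4-one | COc1ccc(cc1)-c1cc(=O)c2c(O)cc(OC(C)C)cc2o1 | intermediate
3 | 5-hydroxy-6-iodo-7-isopropoxy-2-(4-methoxyphenyl)chromen-4-one | COc1ccc(cc1)-c1cc(=O)c2c(O)c(I)c(OC(C)C)cc2o1 | intermediate
4 | 6-iodo-7-isopropoxy-5-methoxy-2-(4-methoxyphenyl)chromen-4-one | COc1ccc(cc1)-c1cc(=O)c2c(OC)c(I)c(OC(C)C)cc2o1 | intermediate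
5 | chloroacetaldehyde dimethyl acetal | COC(CCl)OC | starting material
6 | lithium methoxyacetylide | COC#C[Li] | intermediate
7 | methoxyethynylzinc chloride | COC#C[Zn]Cl | intermediate
8 | 7-isopropoxy-5-methoxy-6-(methoxyethynyl)-2-(4-methoxyphenyl)chromen-4-one | COC#Cc1c(OC(C)C)cc2oc(-c3ccc(OC)cc3)cc(=O)c2c1OC | intermediate
9 | 3-ethoxycyclobut-2-en-1-one | CCOC1=CC(=O)C1 | starting material
10 | 3-ethoxybuta-1,3-dien-1-one (ethoxyvinylketene) | C=C(OCC)C=C=O | intermediate
11 | 4-(1-ethoxyvinyl)-3-methoxy-2-[7-isopropoxy-5-methoxy-2-(4-methoxyphenyl)-4-oxochromen-6-yl]cyclobut-2-en-1-one (racemic) | C=C(OCC)C1C(OC)=C(c2c(OC(C)C)cc3oc(-c4ccc(OC)cc4)cc(=O)c3c2OC)C1=O | intermediate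
12 | 5-ethoxy-3-methoxy-2-[7-isopropoxy-5-methoxy-2-(4-methoxyphenyl)-4-oxochromen-6-yl]hexa-1,3,5-trien-1-one, ketene and ethoxyvinyl groups cis on the central double bond | C=C(OCC)\C=C(OC)/C(=C=O)c1c(OC(C)C)cc2oc(-c3ccc(OC)cc3)cc(=O)c2c1OC | intermediate
13 | 5-ethoxy-3-methoxy-2-[7-isopropoxy-5-methoxy-2-(4-methoxyphenyl)-4-oxochromen-6-yl]cyclohexa-2,4-dien-1-one | CCOC1=CC(OC)=C(c2c(OC(C)C)cc3oc(-c4ccc(OC)cc4)cc(=O)c3c2OC)C(=O)C1 | intermediate
14 | 6-(4-ethoxy-2-hydroxy-6-methoxyphenyl)-7-isopropoxy-5-methoxy-2-(4-methoxyphenyl)chromen-4-one | CCOc1cc(O)c(-c2c(OC(C)C)cc3oc(-c4ccc(OC)cc4)cc(=O)c3c2OC)c(OC)c1 | intermediate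
15 | 5-ethoxy-3-methoxy-2-[7-isopropoxy-5-methoxy-2-(4-methoxyphenyl)-4-oxochromen-6-yl]phenyl acetate | CCOc1cc(OC(C)=O)c(-c2c(OC(C)C)cc3oc(-c4ccc(OC)cc4)cc(=O)c3c2OC)c(OC)c1 | intermediate
16 | 6-(3-acetyl-4-ethoxy-2-hydroxy-6-methoxyphenyl)-7-isopropoxy-5-methoxy-2-(4-methoxyphenyl)chromen-4-one | CCOc1cc(OC)c(-c2c(OC(C)C)cc3oc(-c4ccc(OC)cc4)cc(=O)c3c2OC)c(O)c1C(C)=O | intermediate
17 | 4-methoxybenzaldehyde | COc1ccc(C=O)cc1 | starting material
18 | 6-{4-ethoxy-2-hydroxy-6-methoxy-3-[(E)-3-(4-methoxyphenyl)prop-2-enoyl]phenyl}-7-isopropoxy-5-methoxy-2-(4-methoxyphenyl)chromen-4-one | CCOc1cc(OC)c(-c2c(OC(C)C)cc3oc(-c4ccc(OC)cc4)cc(=O)c3c2OC)c(O)c1C(=O)/C=C/c1ccc(OC)cc1 | intermediate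
19 | 5-ethoxy-8-[7-isopropoxy-5-methoxy-2-(4-methoxyphenyl)-4-oxochromen-6-yl]-7-methoxy-2-(4-methoxyphenyl)chromen-4-one | CCOc1cc(OC)c(-c2c(OC(C)C)cc3oc(-c4ccc(OC)cc4)cc(=O)c3c2OC)c2oc(-c3ccc(OC)cc3)cc(=O)c12 | intermediate
20 | 8-[5,7-dihydroxy-2-(4-methoxyphenyl)-4-oxochromen-6-yl]-5-hydroxy-7-methoxy-2-(4-methoxyphenyl)chromen-4-one (CNP0146326.0) | COc1ccc(-c2cc(=O)c3c(O)c(-c4c(OC)cc(O)c5c(=O)cc(-c6ccc(OC)cc6)oc45)c(O)cc3o2)cc1 | target

Total step count: 9. Longest linear sequence: 9 steps (1 → 20).

**Steps most likely to fail**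

**Step 5.** The alkyne carbon that must attack the ketene carries an aryl group with two ortho alkoxy substituents. The [2+2] addition may therefore be slower than self-consumption of the transient ketene or slow thermal decay of the ynol ether.

The fallback gives up growing ring A and joins two finished flavones at C6–C8. It sets out from iodide 4 and comes back at target 20.
- Commercial 5,7-dimethoxy-2-(4-methoxyphenyl)chromen-4-one F1 is iodinated at C8, the site that fully O-alkylated 5,7-dioxygenated flavones offer to electrophiles (NIS, cat. CF3CO2H, MeCN). This gives 8-iodo-5,7-dimethoxy-2-(4-methoxyphenyl)chromen-4-one F2.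
- Miyaura borylation (B2pin2, PdCl2(dppf), KOAc, dioxane, 90 °C) gives 5,7-dimethoxy-2-(4-methoxyphenyl)-8-(4,4,5,5-tetramethyl-1,3,2-dioxaborolan-2-yl)chromen-4-one F3.
- Suzuki–Miyaura coupling with 4 (Pd2(dba)3, SPhos, K3PO4, PhMe/H2O, 100 °C) gives 8-[7-isopropoxy-5-methoxy-2-(4-methoxyphenyl)-4-oxochromen-6-yl]-5,7-dimethoxy-2-(4-methoxyphenyl)chromen-4-one F4.
- BCl3 under the conditions of step 9 removes the isopropyl and the two peri methyl groups and delivers 20.

**Step 4.** Oxidative addition and transmetalation at the crowded C6 may be slow. The acid-sensitive ynol ether may also be hydrated during coupling, work-up or chromatography.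

The fallback makes the triple bond on the arene by elimination instead of importing it by cross-coupling. It sets out from 4 and comes back at 8.
- Iodine–magnesium exchange (iPrMgCl·LiCl, THF, −40 °C) gives [7-isopropoxy-5-methoxy-2-(4-methoxyphenyl)-4-oxochromen-6-yl]magnesium chloride F5.
- Acylation of F5 with N,2-dimethoxy-N-methylacetamide gives 7-isopropoxy-5-methoxy-6-(methoxyacetyl)-2-(4-methoxyphenyl)chromen-4-one F6.
- Chelation-controlled enolisation and triflation (LiN(SiMe3)2, PhNTf2, THF, −78 °C) gives (Z)-2-methoxy-1-[7-isopropoxy-5-methoxy-2-(4-methoxyphenyl)-4-oxochromen-6-yl]vinyl trifluoromethanesulfonate F7, in which hydrogen and triflate are anti.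
- KOtBu (THF, −78 °C → rt) eliminates the triflate to give 8.

**Step 6.** Acylation may drift to the carbon para to the phenol, between the two alkoxy groups. Prolonged Lewis-acid exposure may also cause loss of a protecting group.

The fallback uses a directed formylation that can only reach the ortho carbon and then adjusts carbon count and oxidation level. It sets out from 14 and comes back at 16.
- Casnati–Skattebøl formylation through the magnesium phenoxide (MgCl2, Et3N, paraformaldehyde, MeCN, reflux) gives 6-ethoxy-2-hydroxy-4-methoxy-3-[7-isopropoxy-5-methoxy-2-(4-methoxyphenyl)-4-oxochromen-6-yl]benzaldehyde F8.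
- MeMgBr (2.2 equiv, THF, −78 °C) adds to the aldehyde faster than to the vinylogous-ester carbonyl of the flavone. This gives 6-[4-ethoxy-2-hydroxy-3-(1-hydroxyethyl)-6-methoxyphenyl]-7-isopropoxy-5-methoxy-2-(4-methoxyphenyl)chromen-4-one F9, whose carbinol configuration is irrelevant.
- MnO2 (CH2Cl2, rt) oxidises the benzylic alcohol to 16.

**Further compounds**
F1 | step 5 | 5,7-dimethoxy-2-(4-methoxyphenyl)chromen-4-one (bought) | COc1ccc(cc1)-c1cc(=O)c2c(OC)cc(OC)cc2o1
F2 | step 5 | 8-iodo-5,7-dimethoxy-2-(4-methoxyphenyl)chromen-4-one | COc1ccc(cc1)-c1cc(=O)c2c(OC)cc(OC)c(I)c2o1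
F3 | step 5 | 5,7-dimethoxy-2-(4-methoxyphenyl)-8-(4,4,5,5-tetramethyl-1,3,2-dioxaborolan-2-yl)chromen-4-one | COc1ccc(cc1)-c1cc(=O)c2c(OC)cc(OC)c(B3OC(C)(C)C(C)(C)O3)c2o1
F4 | step 5 | 8-[7-isopropoxy-5-methoxy-2-(4-methoxyphenyl)-4-oxochromen-6-yl]-5,7-dimethoxy-2-(4-methoxyphenyl)chromen-4-one | COc1cc(OC)c(-c2c(OC(C)C)cc3oc(-c4ccc(OC)cc4)cc(=O)c3c2OC)c2oc(-c3ccc(OC)cc3)cc(=O)c12
F5 | step 4 | [7-isopropoxy-5-methoxy-2-(4-methoxyphenyl)-4-oxochromen-6-yl]magnesium chloride | COc1ccc(cc1)-c1cc(=O)c2c(OC)c([Mg]Cl)c(OC(C)C)cc2o1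
F6 | step 4 | 7-isopropoxy-5-methoxy-6-(methoxyacetyl)-2-(4-methoxyphenyl)chromen-4-one | COCC(=O)c1c(OC(C)C)cc2oc(-c3ccc(OC)cc3)cc(=O)c2c1OC
F7 | step 4 | (Z)-2-methoxy-1-[7-isopropoxy-5-methoxy-2-(4-methoxyphenyl)-4-oxochromen-6-yl]vinyl trifluoromethanesulfonate | CO/C=C(\OS(=O)(=O)C(F)(F)F)c1c(OC(C)C)cc2oc(-c3ccc(OC)cc3)cc(=O)c2c1OC
F8 | step 6 | 6-ethoxy-2-hydroxy-4-methoxy-3-[7-isopropoxy-5-methoxy-2-(4-methoxyphenyl)-4-oxochromen-6-yl]benzaldehyde | CCOc1cc(OC)c(-c2c(OC(C)C)cc3oc(-c4ccc(OC)cc4)cc(=O)c3c2OC)c(O)c1C=O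
F9 | step 6 | 6-[4-ethoxy-2-hydroxy-3-(1-hydroxyethyl)-6-methoxyphenyl]-7-isopropoxy-5-methoxy-2-(4-methoxyphenyl)chromen-4-one | CCOc1cc(OC)c(-c2c(OC(C)C)cc3oc(-c4ccc(OC)cc4)cc(=O)c3c2OC)c(O)c1C(C)O
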